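In a one-step world a flask has one time constant, fixed by what stands in it, and the earlier runs test that picture by changing the substrate charge while holding the reagent charge.

| setting | noon | autumn | winter | dawn | north | south | east | west | south-west | north-west |
|---|---|---|---|---|---|---|---|---|---|---|
| substrate | 0.021 M | 0.045 M | 0.072 M | 0.054 M | 0.080 M | 0.040 M | 0.054 M | 0.054 M | 0.025 M | 0.040 M |
| reagent | 0.0378 M (fed, over 15 h) | 0.0378 M (fed, over 15 h) | 0.0378 M (fed, over 15 h) | 0.0378 M (fed, over 15 h) | 0.0378 M (fed, over 5.0 h) | 0.0378 M (fed, over 8.0 h) | 0.0378 M (fed, over 15 h) | 0.150 M (fed, over 5.0 h) | 0.0378 M (fed, over 8.0 h) | 0.0378 M (fed, over 10 h) |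
| free catalyst | 0.12 mM | 0.12 mM | 0.12 mM | 0.11 mM | 0.40 mM | 0.12 mM | 0.12 mM | 0.12 mM | 0.040 mM | 0.030 mM |
| remark | run made earlier; the fed solution adds 1.0 times the starting volume | run made earlier; the fed solution adds 1.0 times the starting volume | run made earlier; the fed solution adds 1.0 times the starting volume | run made earlier; the fed solution adds 1.0 times the starting volume | the fed solution adds 1.0 times the starting volume | the fed solution adds 1.0 times the starting volume | the fed solution adds 1.0 times the starting volume | the fed solution adds 1.0 times the starting volume | the fed solution adds 1.0 times the starting volume | the fed solution adds 1.0 times the starting volume |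
| time |  |  |  |  | 3.0 d | 3.0 d | 3.0 d | 3.0 d | 3.0 d | 3.0 d |

| run | time / h | target / % | substrate / % |
|---|---|---|---|
| noon | 4.00 | 4.4 | 97.0 |
| noon | 8.00 | 7.8 | 91.2 |
| noon | 15.0 | 19.2 | 80.4 |
| noon | 25.0 | 36.0 | 62.5 |
| noon | 48.0 | 67.2 | 30.8 |
| autumn | 4.00 | 3.0 | 100.1 |
| autumn | 8.00 | 4.0 | 97.5 |
| autumn | 15.0 | 10.5 | 89.0 |
| autumn | 25.0 | 18.1 | 81.2 |
| autumn | 48.0 | 38.2 | 62.2 |
| winter | 5.00 | 0.6 | 97.1 |
| winter | 12.0 | 6.0 | 96.2 |
| winter | 25.0 | 12.6 | 87.4 |
| winter | 40.0 | 20.9 | 78.5 |
| winter | 48.0 | 25.6 | 74.7 |
| dawn | 4.00 | 0 | 98.7 |
| dawn | 8.00 | 3.8 | 99.1 |
| dawn | 15.0 | 8.6 | 91.7 |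
| dawn | 25.0 | 13.8 | 83.7 |
| dawn | 48.0 | 31.7 | 70.4 |

(readings scatter by 1 percentage point)

- every charge counts on the volume at the start, and the solution that is fed holds the whole dose

- all flasks from highest to lowest amount of target, in percent of the substrate charged, at 3.0 d (north / south / east / west / south-west / north-west)
- the same order at 15 h (north / south / east / west / south-west / north-west)
- the amount of target, in percent of the substrate charged of the flask you put first, at 3.0 d
- the amount of target, in percent of the substrate charged of the flask you put last, at 3.0 d

1. Autumn, with 0.045 M of substrate, holds 0.00473 M of target at 15.0 h and 0.0172 M at 48.0 h, a pace of 3.78 × 10⁻⁴ M h⁻¹ on the starting volume. Winter, with a substrate charge 1.60 times larger, reads 0.0184 M at 48.0 h, so between these two runs the amount of target at that time follows the substrate charge only weakly.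

2. The four runs share one reagent charge, so they do not vary it, and west, with 0.150 M of reagent, lies beyond them. Two views stay open, and each gives west a bound.

3. Lower bound: if extra reagent adds nothing, west, which receives its reagent sooner than autumn, holds at least what autumn holds at 3.0 d with its pace kept from 15.0 h on, namely 0.0263 M, and that is 48.6% of west's substrate.

4. Upper bound: if the pace follows the reagent left (pseudo-first-order in reagent), then, taking one reagent per target, autumn's reagent falls from 0.0331 M to 0.0206 M between those readings. That gives 69.8 h, the reagent clock, meaning the time constant of the reagent left after the feed at 0.12 mM of catalyst. The clock is taken to lengthen in inverse proportion to the catalyst charge.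

5. Counted from time zero, which errs on the high side, this clock has west spend 0.0966 M of reagent by 3.0 d, more than its 0.054 M of substrate, so in this reckoning substrate is the limiting reagent and the ceiling stays at 100%. With one reagent charge in the runs, the hand gets no further, and this reckoning commits to the bracket from 48.6% to 100%.

6. The forecast gives south > west > east > north > south-west > north-west at 3.0 d and north > south > west > east > south-west > north-west at 15 h, with south first at 64% (56% to 72%) and north-west last at 18% (14% to 22%). Its grounds open with “The target forms at an almost constant absolute rate”, and its 57% for west stands inside the bracket, in the lower part.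

7. The simulation gives west > south > north > east > south-west > north-west at 3.0 d and west > north > south > east > south-west > north-west at 15 h. West stands first with 90.8%, inside the bracket, and north-west last with 19.4%.

    catalyst intermediate D → free catalyst + target (k = 63.0 h⁻¹)
    2 catalyst intermediate A → spent catalyst (k = 180 M⁻¹ h⁻¹)
    reagent + free catalyst → catalyst intermediate A (k = 310 M⁻¹ h⁻¹)
    catalyst intermediate C → catalyst intermediate D (k = 1200 h⁻¹)
    substrate + catalyst intermediate B → catalyst intermediate C (k = 1500 M⁻¹ h⁻¹)
    catalyst intermediate A ⇌ released group + catalyst intermediate B (K = 0.0690 M, k = 53.0 h⁻¹)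

West keeps 67.2% of its reagent at 3.00 d, more than the 35.6% the clock leaves, with free catalyst at 13.0%. A neighbour flask is west with 3.0 × 10⁻⁵ M of free catalyst, a quarter of the charge. With the clock taken inversely proportional to catalyst it lengthens to 279 h, so the upper bound falls to 63.2%, and with the pace taken proportional to catalyst the lower bound falls to 12.2%. The neighbour holds 34.3% of target, with 87.6% of its reagent left.

The earlier runs and the new flask were computed with constants of no real substance; the scatter is artificial.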